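Its constants were set for the occasion; the run is a simulation.

What struck me about this flask was its slowness, and I set the charges down to see where that slowness could come from.

    starting material → side product A (k1 = 0.0098 /s)
    starting material ⇌ dormant form (K2 = 1.1, k2 = 0.096 /s)
    starting material + target → side product B (k3 = 0.55 /M/s)
    gas phase ⇌ dissolved gas, rate k4*(csat - [dissolved gas]) (k4 = 0.20 /s, csat = 11 mM)
    starting material + dissolved gas → target (k5 = 3.0 /M/s)

| flask | starting material | gas phase | time |
|---|---|---|---|
| green | 0.050 M | 11 mM (held) | 20 s |
| teal | 0.050 M | 11 mM (held) | 40 s |

- a species is counted by the starting material in it: one side product B counts as two
- at the start none of the gas is dissolved
- run time (green): 20 s

- which of these there is most of at the end, counted by the starting material in it, green (side product B / side product A / starting material / target)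
- which of these there is most of at the end, counted by the starting material in it, teal (side product B / side product A / starting material / target)
- amount of the one of these that there is most of at the end, in percent of the starting material charged, green
- amount of the one of these that there is most of at the end, in percent of the starting material charged, teal

The constants seemed to say two things at once. Free starting material enters the dormant form with a half-life of 7.2 s, counting the forward step alone, and with the gas taken at its saturation of 11 mM it goes to target and side product A with a half-life of 16.2 s. Together these make 4.99 s, which over the 20 s of green would leave 6.22 % free if nothing came back from the dormant form, and yet I could not believe that figure.

The way back from the dormant form runs at 0.0873 /s, faster than the 0.0428 /s at which free starting material is drained, so I treated the dormant form as a resting state in pre-equilibrium, with free and dormant forming one pool of which 47.6 % is free. I called the pool half-life, the half-life of free and dormant together when they drain through the free part only, 34.0 s, leaving out step 3 and the filling of the gas.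

That gave me 31.7 % free in green and 21.1 % in teal. Splitting the drained pool by the two rates gave target 25.8 % in green and 43.0 % in teal, so I committed to starting material leading in green and target in teal.

The forecast named starting material at 33 % for green and target at 28 % for teal, where “target has passed it”.

The simulation gave starting material at 31.0 % in green, with target at 16.1 %, and target at 26.8 % in teal, with starting material at 20.4 %.

Free starting material thus stood close to my pool reckoning, while my target figures stood too high. In teal at 11.0 s the half-life of starting material by the making of target was 30 s, shorter than the 71 s towards side product A, but longer than the 21.0 s I had assumed. For the neighbour of teal with 0.12 M of starting material, the pool half-life as I had written it contains no charge, so with the gas still taken at saturation it again gave 21.1 % of that flask's charge free; the computed value at the end was 21 %, with dissolved gas at 0.00778 M and target at 17.5 %.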